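# Isospiculoic acid A by a tethered radical route: full proposal

## Analysis of the target

Isospiculoic acid A (32) is a 1,3,3a,4,5,7a-hexahydro-2H-inden-2-one. Ring A is a cyclohexene (C3a, C4, C5, C6, C7, C7a, with C6=C7 and ethyl on C7), trans-fused to ring B, a cyclopentanone (C1, C2, C3, carbonyl at C2). Six stereocentres lie on the contiguous atoms C1, C7a, C3a, C3, C4 and C5. Taking β as the face of the C7a hydrogen, the two ring A quaternary carbons carry their ethyl groups β and the carboxyl (C4) and E-styryl (C5) groups α, the C3a hydrogen and C3 methyl are α, and the C1 ethyl is β. Every pair of neighbours around ring B is therefore trans, and C1 and C3 flank the ketone, so both can be corrected by enolisation; only C3a, C7a, C4 and C5 need kinetic control. Sensitive points are the enolisable ketone, a γ,δ-unsaturated acid that can lactonise onto C6=C7 or the styrene under strong acid, and a carboxyl group on a doubly neopentyl carbon that would be hard to free from an ester. The real difficulty is the C4–C5 pair of adjacent fully substituted carbons next to the ring fusion, where ionic C–C bond formation at C5 is disfavoured. The strategy rests on the cis (α,α) relation between the carboxyl carbon on C4 and the styryl carbon on C5: a one-carbon oxygen handle on C4 can carry a two-carbon acetal tether that reaches C5 only from the α face of ring A.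

## Retrosynthetic reasoning

**32 ⇒ 31 ⇒ 30.** The carboxyl group is taken back to the aldehyde 31 and the primary alcohol 30; no skeletal bond is cut. An acid on a doubly neopentyl carbon is best made last by oxidation rather than by ester cleavage, and a CH2–O group on C4 is what a tether needs.

**30 ⇒ 29 ⇒ 27.** The C1–ethyl bond is cut. The C2 ketone activates C1, and C3 already carries its methyl group, so the kinetic enolate can form only toward C1. The forward alkylation must place ethyl β, which is also the thermodynamic outcome.

**27 ⇒ 26 ⇒ 25.** The C2 ketone is traced to a silyl-protected secondary alcohol. This keeps C2 inert toward all carbon nucleophiles and bases used earlier and lets ring B come from a chiral-pool cyclopentenone.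

**25 ⇒ 24 ⇒ 23 ⇒ 22.** The styrene double bond is traced to a benzylic carbinol and the phenyl–carbon bond is cut, leaving lactol 22 and a phenyl nucleophile. The benzylic carbon is then an aldehyde carbon masked as a lactol on the C4 oxygen, which is exactly what an acetal tether leaves behind. The primary hydroxyl group must be capped (24) so that dehydration gives the alkene and not a cyclic ether.

**22 ⇒ 21 ⇒ 20 ⇒ 18.** The C7–ethyl bond is cut at the enol triflate 20. This reveals a C7 ketone in 18, the carbonyl that makes C5 the β carbon of an enone one step earlier. The ketone must be converted before any carbon nucleophile is used.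

**18 ⇒ 17 (key disconnection).** The bond from C5 to the ring CH2 of the tetrahydropyran is cut homolytically. This removes the second quaternary centre and leaves a planar enone β carbon, with the C5 configuration decided by the tether alone. The forward step must close a six-membered ring onto a fully substituted carbon faster than the radical is reduced.

**17 ⇒ 15 + 16.** The acetal C–O bond is cut, giving the neopentyl alcohol 15 and the vinyl ether 16; this is a routine haloacetalisation.

**15 ⇒ 12.** The C5–ethyl bond is cut with a 1,3-carbonyl transposition: the β-ethyl enone is the addition–hydrolysis product of vinylogous ester 12. The ester of 12 can be reduced in the same operation while C7 is masked, so no reoxidation is needed.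

**12 ⇒ 11 ⇒ 9.** The O-methyl bond and then the C4–ethyl bond are cut. C4 becomes quaternary by alkylating a cyclic enolate on the rigid trans-fused bicycle, where ring geometry and the C3 methyl group choose the face. The quaternary C4 in turn directs enol ether formation to the C7 oxygen.

**9 ⇒ 6 + 7.** Ring A is opened at C3a–C4 (Michael) and C5–C6 (Claisen). An unhindered malonate adds easily to the hindered β carbon of 6; the C3 methyl group controls C3a, and C7a is set thermodynamically.

**6 ⇒ 3 + 4, 3 ⇒ 1.** The acyl bond at C7a is cut (cross-coupling of enol triflate 3 with stannane 4), and then the C3–methyl bond (conjugate addition to 1 with enolate trapping). The single stereocentre of commercial 1 fixes the absolute configuration of the whole route.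

## Alternatives that were turned down

**Alternative 1: carbonylative enyne cyclisation that forms both rings.**
- Disconnection: C3a–C7a, C1–C2 and C2–C3 are cut together, which removes CO and opens the bicycle to the acyclic dienyne A2.
- Forward key step: under CO with [Rh(CO)2Cl]2, the alkyne, the distal alkene of the diene and CO combine in a [2+2+1] reaction that closes ring A and the cyclopentenone, giving dienone A1.
- For it: three C–C bonds, both rings and the C2 carbonyl arise in one catalytic step, and the C6=C7 ethyl-bearing alkene survives as the unreacted half of the diene. In ring-forming economy this is clearly stronger than the chosen route.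
- Against it: A2 must already contain C4 and C5 as adjacent quaternary stereocentres in an open chain, where no ring or tether relates them, so the hardest problem is only moved earlier. Both π partners are internal and the 1,7-tether is slow to close. C7a would be set only by induction from the remote quaternary carbons. A1 has a tetrasubstituted C3=C3a enone, so the C3a hydrogen must later be delivered trans to C7a–H next to quaternary C4, a reduction whose face selectivity is hard to predict. The nitrile still has to become the styrene and a methyl ester on C4 has to be cleaved.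
- Comparison: the chosen strategy is longer, but each stereocentre is set on a ring (C3a by anti addition, C7a by equilibration, C4 by enolate alkylation, C5 by the tether).

**Alternative 2: ring-contracting ester enolate Claisen rearrangement.**
- Disconnection: the C4–C5 bond is cut and C7 is reconnected to the carboxyl oxygen, giving A4, the trimethylsilyl ketene acetal of a δ-lactone whose ring oxygen is bonded to C7.
- Forward key step: A4 undergoes a [3,3] shift through a boat enforced by the lactone ring, forming C4–C5, breaking C7–O and moving the alkene to C6=C7, to give the ring A acid A3.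
- For it: it makes the bond between the two quaternary carbons directly and sets both in one concerted step. The ketene acetal geometry is fixed by the ring, the carboxyl group appears at its final oxidation level and the styryl group is already present. On the central C4/C5 problem and on redox economy it is stronger than the chosen route.
- Against it: the new σ bond joins two fully substituted carbons in a boat that forces the C3a side chain axial beside the C5 ethyl group. The tertiary allylic C7–O bond can ionise or eliminate instead. The C5 configuration depends on a geometrically pure trisubstituted diene. A4 needs four contiguous stereocentres (C3, C3a, C7a, C7) before the key step. After it, ring B must still be closed through C1–C2, creating C1.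
- Comparison: the chosen strategy forms C5 by a radical addition with an early transition state that tolerates congestion, on a bicycle assembled by a robust annulation. It pays with redox and protecting-group steps.

**Alternative 3: carbenoid C–H insertion to close ring B.**
- Disconnection: C3–C3a is cut, opening ring B to A6, a cyclohexane bearing an α-diazo β-keto ester chain on C7a.
- Forward key step: Rh2(OAc)4 generates the carbenoid, which inserts 1,5 into a C–H bond of the C3a methylene to give the trans-hydrindane β-keto ester A5.
- For it: five-membered ring closure by insertion is dependable and favours the trans fusion, no chiral cyclopentane building block is needed, and ring A can come from a symmetric cyclohexane. On ring B it is at least as strong as the chosen route, which buys ring B from the chiral pool and keeps C2 masked for many steps.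
- Against it: the C3a methylene is neopentyl and sits next to the ester-bearing C4, so it is hindered and inductively deactivated toward an electrophilic carbenoid. Insertion into the methyl C–H of the C1 ethyl group (also 1,5) and ylide formation at a ketal oxygen on C7 compete. The ester on C3 has to be exchanged for methyl and the C5 carbinol turned into the styrene. Above all, the key step does nothing for the vicinal quaternary pair, which must be built beforehand without the help of a tether.
- Comparison: the chosen strategy spends its key step on the most difficult bond, the one at C5.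

Key step: step 8

## Remarks on the chemistry

- All bicyclic compounds are numbered as in the target (indene numbering); β is the face of the C7a hydrogen, α the face of the C3a hydrogen.
- C2 is carried as the β tert-butyldimethylsilyl ether and oxidised to the ketone only in step 16. It is a spectator in the key step, and this lets ring B come from enantiopure 1 (a 3-acylcyclopent-3-enone ketal would be reached less directly).
- 9 and 10 are drawn as one tautomer. The acetal and benzylic carbinol centres in 17, 18 and 20 to 24 form as epimer mixtures that converge later.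

## Route

**Step 1**
Reactants: 1 (R)-4-(tert-butyldimethylsilyloxy)cyclopent-2-en-1-one
Product: 3 (3R,4R)-4-(tert-butyldimethylsilyloxy)-3-methylcyclopent-1-en-1-yl trifluoromethanesulfonate, via lithium enolate 2 (not isolated)
Conditions: MeLi (2 equiv), CuI, Et2O, 0 °C; add 1, THF, −78 °C; then N-(5-chloropyridin-2-yl)bis(trifluoromethanesulfonimide), −78 °C to rt
Reagents that add atoms: methyllithium (used as Me2CuLi), [Li]C; N-(5-chloropyridin-2-yl)bis(trifluoromethanesulfonimide), O=S(=O)(N(c1ccc(Cl)cn1)S(=O)(=O)C(F)(F)F)C(F)(F)F
Why: Conjugate addition of a Gilman cuprate to a 4-silyloxycyclopentenone occurs anti to the silyloxy group, so the methyl group (C3) is set trans to the C2 oxygen; the regiodefined enolate is trapped on oxygen by the pyridyl triflimide, the standard triflation of cuprate-derived enolates, which places the double bond where the acetyl group is needed.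

**Step 2**
Reactants: 3 enol triflate; 4 tributyl(1-ethoxyvinyl)stannane
Product: 6 1-[(3R,4R)-4-(tert-butyldimethylsilyloxy)-3-methylcyclopent-1-en-1-yl]ethan-1-one, via ethoxydiene 5 (not isolated)
Conditions: Pd(PPh3)4 (5 mol %), LiCl, THF, 65 °C; then 1 M HCl, THF, 0 °C
Reagents that add atoms: water, O
Why: Stille coupling of an enol triflate with an α-alkoxyvinylstannane (oxidative addition to zerovalent palladium, chloride-assisted transmetallation), followed by hydrolysis of the enol ether to the methyl ketone, is a reliable acylation of an enol triflate. The allylic stereocentre is not touched and brief dilute acid spares the secondary silyl ether.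

**Step 3**
Reactants: 6 acetylcyclopentene; 7 dimethyl malonate
Product: 9 methyl 2β-(tert-butyldimethylsilyloxy)-3α-methyl-5,7-dioxo-3aα,7aβ-octahydroindene-4-carboxylate (enolised; C4 stereolabile), via Michael adduct 8 (not isolated)
Conditions: NaOMe (1.1 equiv), MeOH, 0 °C to rt; then NaOMe (1.1 equiv), reflux; aq. HCl to pH 3, 0 °C
Reagents that add atoms: none
Why: Michael addition followed by Claisen condensation is the classical cyclohexane-1,3-dione annulation: the unhindered malonate anion adds to C3a anti to the adjacent C3 methyl, the adduct protonates at C7a to the all-trans cyclopentane, and the methyl ketone enolate closes ring A on one ester, the dione enolate being the thermodynamic sink. C7a remains α to a carbonyl, so the trans ring fusion can be secured by equilibration; C4 is fixed in step 4.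

**Step 4**
Reactants: 9 dione ester
Product: 11 methyl 2β-(tert-butyldimethylsilyloxy)-4β-ethyl-3α-methyl-5,7-dioxo-3aα,7aβ-octahydroindene-4α-carboxylate, via dilithium dianion 10 (not isolated)
Conditions: LiN(iPr)2 (2.2 equiv), THF, DMPU, −78 to −20 °C; EtI, −78 to 0 °C; aq. HCl to pH 4
Reagents that add atoms: iodoethane, CCI
Why: Alkylation of a 1,3-dicarbonyl dianion occurs at its last-formed, most basic carbon: after the dione is deprotonated, the second equivalent removes the C4 proton α to the ester, and this ester enolate is ethylated in preference to the delocalised dione anion. The electrophile should enter on the β face, antiperiplanar to the axial C3a–H and away from the α methyl on C3, placing ethyl β (axial) and the ester α at the new quaternary C4.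

**Step 5**
Reactants: 11 quaternary dione ester
Product: 12 methyl 2β-(tert-butyldimethylsilyloxy)-4β-ethyl-7-methoxy-3α-methyl-5-oxo-2,3,3aα,4,5,7aβ-hexahydro-1H-indene-4α-carboxylate
Conditions: Me2SO4, K2CO3, acetone, reflux
Reagents that add atoms: dimethyl sulfate, COS(=O)(=O)OC
Why: O-Alkylation of a cyclic 1,3-dione enolate by a hard electrophile gives the vinylogous ester; the oxygen on C7 is flanked by a methine whereas that on C5 is flanked by the quaternary C4, so methylation at the C7 oxygen should dominate, and the regioisomer would be removed by chromatography.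

**Step 6**
Reactants: 12 vinylogous ester
Product: 15 2β-(tert-butyldimethylsilyloxy)-4β,5-diethyl-4α-(hydroxymethyl)-3α-methyl-1,2,3,3aα,4,7aβ-hexahydro-7H-inden-7-one, via lithium alkoxide 13 (not isolated), via aluminate diol 14 (not isolated)
Conditions: EtLi (1.3 equiv), THF, −78 °C; LiAlH4, −78 to 0 °C; 1 M HCl, THF, 0 °C to rt
Reagents that add atoms: ethyllithium, [Li]CC; water, O
Why: Stork–Danheiser transposition combined with ester reduction: ethyllithium adds 1,2 to the C5 carbonyl (not enolisable on the C4 side and more electrophilic than the neopentyl ester), LiAlH4 then reduces the ester while C7 is still masked as its enol ether, and aqueous acid ionises the tertiary allylic alcohol and hydrolyses the enol ether to the transposed enone with ethyl on C5. The hydroxymethyl enone is obtained without a separate reoxidation, and the C5 carbinol configuration is irrelevant.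

**Step 7**
Reactants: 15 enone alcohol; 16 ethyl vinyl ether
Product: 17 4α-[(2-bromo-1-ethoxyethoxy)methyl]-2β-(tert-butyldimethylsilyloxy)-4β,5-diethyl-3α-methyl-1,2,3,3aα,4,7aβ-hexahydro-7H-inden-7-one (both acetal epimers)
Conditions: N-bromosuccinimide, 16 (5 equiv), CH2Cl2, −78 to 0 °C; Et3N quench
Reagents that add atoms: N-bromosuccinimide, O=C1CCC(=O)N1Br
Why: Bromoacetalisation: the vinyl ether is brominated and the neopentyl alcohol captures the α-bromo oxocarbenium ion, the standard preparation of haloacetal radical precursors. The electron-poor enone is inert, and the new acetal centre is of no consequence.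

**Step 8 (key step)**
Reactants: 17 bromoacetal
Product: 18 2β-(tert-butyldimethylsilyloxy)-4β,5β-diethyl-3α-methyl-3aα,7aβ-octahydroinden-7-one bridged on the α face from C4 to C5 by CH2–O–CH(OEt)–CH2 (cis-fused 2-ethoxytetrahydropyran; both acetal epimers)
Conditions: Bu3SnH (1.3 equiv, syringe pump, 8 h), AIBN (0.2 equiv), benzene, 80 °C, 5 mM
Reagents that add atoms: none
Why: This is an Ueno–Stork haloacetal radical cyclisation. Bromine abstraction by the stannyl radical gives a primary, nucleophilic alkyl radical that adds to C5, the β carbon of the enone, in a 6-exo-trig closure that forms the tetrahydropyran and the C5–CH2 bond; the resulting C6 radical, stabilised by the C7 carbonyl, takes hydrogen from Bu3SnH and carries the chain. The closest known reaction type is the bromoacetal radical cyclisation onto cyclic enones, which is used to build quaternary carbons that resist organocopper conjugate addition, because the early, long-bonded transition state is little affected by fully substituted neighbours. C5 is the only new stereocentre that matters: the four-atom tether starts from the pseudo-equatorial α CH2O group on C4 and can reach only the α lobe of the C5 p orbital (axial attack), so the pyran is necessarily cis-fused and the future styryl carbon is cis to the future carboxyl carbon, whereas a trans-fused product would need in-plane attack. The step needs 6-exo over 7-endo selectivity, which the enone polarity (attack at the β carbon gives the carbonyl-stabilised radical) and the smaller ring both favour. It also needs cyclisation to outrun reduction of the open radical, which the high effective molarity of a radical anchored on a quaternary carbon and the low stationary stannane concentration should secure. 1,5-Hydrogen transfer has no partner, since the reachable C–H bonds are 1,4 or 1,6 to the radical carbon. The acetal carbon is formed as both epimers, which is immaterial because it later becomes the sp2 benzylic carbon.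

**Step 9**
Reactants: 18 keto acetal
Product: 20 C6=C7 enol trifluoromethanesulfonate of 18, via potassium enolate 19 (not isolated)
Conditions: KN(SiMe3)2, THF, −78 °C; N-phenylbis(trifluoromethanesulfonimide), −78 to 0 °C
Reagents that add atoms: N-phenylbis(trifluoromethanesulfonimide), O=S(=O)(N(c1ccccc1)S(=O)(=O)C(F)(F)F)C(F)(F)F
Why: Kinetic deprotonation by a hindered amide base should remove a proton from the C6 methylene rather than the C7a ring-fusion methine, and O-triflation fixes the C6=C7 enol. The cyclic acetal and the silyl ether are stable to base.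

**Step 10**
Reactants: 20 enol triflate
Product: 21 7-ethyl C6=C7 alkene (cyclic ethyl acetal and 2β silyl ether retained)
Conditions: Et2Zn (2 equiv), Pd(dppf)Cl2 (5 mol %), THF, 60 °C
Reagents that add atoms: diethylzinc, CC[Zn]CC
Why: Negishi coupling: oxidative addition of the enol triflate to zerovalent palladium, transmetallation from Et2Zn and reductive elimination, which with the wide-bite-angle dppf ligand outruns β-hydride elimination. The C7 ethyl group and the C6=C7 double bond of the target are now in place.

**Step 11**
Reactants: 21 ethyl acetal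
Product: 22 lactol (2-hydroxytetrahydropyran in place of the 2-ethoxytetrahydropyran)
Conditions: AcOH/THF/H2O (3:1:1), 40 °C
Reagents that add atoms: water, O
Why: Acid hydrolysis of the mixed ethyl tetrahydropyranyl acetal, which ionises by loss of ethanol far more readily than a hindered secondary silyl ether is cleaved, gives the lactol as the masked aldehyde of the future benzylic carbon.

**Step 12**
Reactants: 22 lactol
Product: 23 diol with 4α-CH2OH and 5α-CH2CH(OH)Ph (both carbinol epimers)
Conditions: PhMgBr (4 equiv), THF, 0 °C to rt; aq. NH4Cl
Reagents that add atoms: phenylmagnesium bromide, Br[Mg]c1ccccc1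
Why: Grignard addition to the hydroxy aldehyde in equilibrium with the lactol magnesium alkoxide; no other electrophilic group is present, since neither C7 nor C2 carries a carbonyl at this stage. The benzylic carbinol epimers converge in step 14.

**Step 13**
Reactants: 23 diol
Product: 24 primary tert-butyldiphenylsilyl ether of 23
Conditions: tert-butyl(chloro)diphenylsilane, imidazole, DMF, rt to 40 °C
Reagents that add atoms: tert-butyl(chloro)diphenylsilane, CC(C)(C)[Si](Cl)(c1ccccc1)c1ccccc1
Why: Selective silylation: the bulky silyl chloride discriminates strongly in favour of a primary over a secondary hydroxyl group. Capping the primary alcohol keeps it from closing a tetrahydropyran onto the benzylic position during dehydration.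

**Step 14**
Reactants: 24 benzylic alcohol
Product: 25 5α-[(E)-2-phenylethenyl] compound (E-styrene)
Conditions: methyl N-(triethylammoniumsulfonyl)carbamate (Burgess reagent), toluene, 70 °C
Reagents that add atoms: none
Why: Burgess dehydration: the sulfamate ester of the secondary benzylic alcohol undergoes thermal syn elimination toward the only β hydrogens (the CH2 on C5), giving the conjugated E-styrene, the geometry that keeps phenyl and the quaternary C5 apart.

**Step 15**
Reactants: 25 bis(silyl ether)
Product: 26 2β-alcohol (primary tert-butyldiphenylsilyl ether retained)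
Conditions: HF·pyridine, pyridine, THF, 0 °C to rt
Reagents that add atoms: none
Why: Buffered hydrogen fluoride cleaves the secondary tert-butyldimethylsilyl ether much faster than the bulkier neopentyl tert-butyldiphenylsilyl ether, exposing only the C2 hydroxyl group.

**Step 16**
Reactants: 26 secondary alcohol
Product: 27 C2 ketone
Conditions: Dess–Martin periodinane, NaHCO3, CH2Cl2, rt
Reagents that add atoms: none
Why: Dess–Martin oxidation of the secondary alcohol under buffered conditions leaves both alkenes and the silyl ether alone. C3 becomes enolisable, but its α methyl (trans to the C3a–C4 bond) is the thermodynamically preferred arrangement.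

**Step 17**
Reactants: 27 ketone
Product: 29 1β-ethyl ketone, via lithium enolate 28 (not isolated)
Conditions: LiN(iPr)2 (1.1 equiv), THF, −78 °C; EtI (5 equiv), DMPU, −78 to −30 °C
Reagents that add atoms: iodoethane, CCI
Why: Kinetic enolate alkylation: the amide base removes a proton from the C1 methylene rather than the C3 methine, and iodoethane attacks the enolate on the β face, anti to the C7a–C7 bond. The ethyl group is thus trans to ring A on C7a, which is also the thermodynamic arrangement reachable by base equilibration.

**Step 18**
Reactants: 29 silyl ether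
Product: 30 4α-(hydroxymethyl) ketone
Conditions: Bu4NF, THF, rt to 45 °C; aq. NH4Cl
Reagents that add atoms: none
Why: Fluoride cleavage of the remaining silyl ether liberates the primary alcohol; the mildly basic fluoride can only equilibrate C1 and C3 toward the all-trans ring B already in place.

**Step 19**
Reactants: 30 primary alcohol
Product: 31 4α-carbaldehyde
Conditions: Dess–Martin periodinane, NaHCO3, CH2Cl2, rt
Reagents that add atoms: none
Why: Dess–Martin oxidation of the neopentyl primary alcohol gives an aldehyde that has no α hydrogen and therefore cannot epimerise.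

**Step 20**
Reactants: 31 aldehyde
Product: 32 isospiculoic acid A
Conditions: NaClO2, NaH2PO4, 2-methylbut-2-ene, t-BuOH/H2O, rt
Reagents that add atoms: sodium chlorite, [Na+].[O-]Cl=O
Why: Pinnick oxidation converts the hindered, non-enolisable aldehyde into the carboxylic acid; the alkene scavenger consumes hypochlorous acid so that the styrene and ring alkene are not chlorinated, and the buffered medium avoids acid-induced lactonisation.

## Compound list

1 | (R)-4-(tert-butyldimethylsilyloxy)cyclopent-2-en-1-one | O=C1C=C[C@H](O[Si](C)(C)C(C)(C)C)C1 | starting material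
2 | lithium (3R,4R)-4-(tert-butyldimethylsilyloxy)-3-methylcyclopent-1-en-1-olate | [Li+].[O-]C1=C[C@@H](C)[C@H](O[Si](C)(C)C(C)(C)C)C1 | intermediate (not isolated)
3 | (3R,4R)-4-(tert-butyldimethylsilyloxy)-3-methylcyclopent-1-en-1-yl trifluoromethanesulfonate | O=S(=O)(OC1=C[C@@H](C)[C@H](O[Si](C)(C)C(C)(C)C)C1)C(F)(F)F | intermediate
4 | tributyl(1-ethoxyvinyl)stannane | CCCC[Sn](CCCC)(CCCC)C(=C)OCC | starting material
5 | tert-butyl{[(1R,2R)-4-(1-ethoxyethenyl)-2-methylcyclopent-3-en-1-yl]oxy}dimethylsilane | C=C(OCC)C1=C[C@@H](C)[C@H](O[Si](C)(C)C(C)(C)C)C1 | intermediate (not isolated)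
6 | 1-[(3R,4R)-4-(tert-butyldimethylsilyloxy)-3-methylcyclopent-1-en-1-yl]ethan-1-one | CC(=O)C1=C[C@@H](C)[C@H](O[Si](C)(C)C(C)(C)C)C1 | intermediate
7 | dimethyl malonate | COC(=O)CC(=O)OC | starting material
8 | dimethyl 2-[2-acetyl-4-(tert-butyldimethylsilyloxy)-5-methylcyclopentyl]malonate, all ring neighbours trans | COC(=O)C(C(=O)OC)[C@H]1[C@H](C(C)=O)C[C@@H](O[Si](C)(C)C(C)(C)C)[C@@H]1C | intermediate (not isolated)
9 | methyl 2β-(tert-butyldimethylsilyloxy)-3α-methyl-5,7-dioxo-3aα,7aβ-octahydroindene-4-carboxylate (triketo tautomer drawn, C4 stereolabile) | O=C1CC(=O)C(C(=O)OC)[C@H]2[C@H]1C[C@@H](O[Si](C)(C)C(C)(C)C)[C@@H]2C | intermediate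
10 | dilithium dianion of 9 (dione enolate and C4 ester enolate) | [Li+].[Li+].O=C1C=C([O-])C(=C([O-])OC)[C@H]2[C@H]1C[C@@H](O[Si](C)(C)C(C)(C)C)[C@@H]2C | intermediate (not isolated)
11 | methyl 2β-(tert-butyldimethylsilyloxy)-4β-ethyl-3α-methyl-5,7-dioxo-3aα,7aβ-octahydroindene-4α-carboxylate | O=C1CC(=O)[C@@](CC)(C(=O)OC)[C@H]2[C@H]1C[C@@H](O[Si](C)(C)C(C)(C)C)[C@@H]2C | intermediate
12 | methyl 2β-(tert-butyldimethylsilyloxy)-4β-ethyl-7-methoxy-3α-methyl-5-oxo-2,3,3aα,4,5,7aβ-hexahydro-1H-indene-4α-carboxylate | COC1=CC(=O)[C@@](CC)(C(=O)OC)[C@H]2[C@H]1C[C@@H](O[Si](C)(C)C(C)(C)C)[C@@H]2C | intermediate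
13 | lithium alkoxide of the C5 ethyl carbinol from 12 (ester intact) | [Li+].COC1=CC([O-])(CC)[C@@](CC)(C(=O)OC)[C@H]2[C@H]1C[C@@H](O[Si](C)(C)C(C)(C)C)[C@@H]2C | intermediate (not isolated)
14 | 2β-(tert-butyldimethylsilyloxy)-4β,5-diethyl-4α-(hydroxymethyl)-7-methoxy-3α-methyl-2,3,3aα,4,5,7aβ-hexahydro-1H-inden-5-ol (present as its aluminate; neutral form drawn) | COC1=CC(O)(CC)[C@@](CC)(CO)[C@H]2[C@H]1C[C@@H](O[Si](C)(C)C(C)(C)C)[C@@H]2C | intermediate (not isolated)
15 | 2β-(tert-butyldimethylsilyloxy)-4β,5-diethyl-4α-(hydroxymethyl)-3α-methyl-1,2,3,3aα,4,7aβ-hexahydro-7H-inden-7-one | O=C1C=C(CC)[C@@](CC)(CO)[C@H]2[C@H]1C[C@@H](O[Si](C)(C)C(C)(C)C)[C@@H]2C | intermediate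
16 | ethyl vinyl ether | C=COCC | starting material
17 | 4α-[(2-bromo-1-ethoxyethoxy)methyl]-2β-(tert-butyldimethylsilyloxy)-4β,5-diethyl-3α-methyl-1,2,3,3aα,4,7aβ-hexahydro-7H-inden-7-one | O=C1C=C(CC)[C@@](CC)(COC(CBr)OCC)[C@H]2[C@H]1C[C@@H](O[Si](C)(C)C(C)(C)C)[C@@H]2C | intermediate (key-step precursor)
18 | tricyclic keto acetal: 4β,5β-diethyl trans-hydrindan-7-one with α-face CH2–O–CH(OEt)–CH2 bridge from C4 to C5, 2β-silyloxy, 3α-methyl | O=C1C[C@@]2(CC)CC(OCC)OC[C@@]2(CC)[C@H]3[C@H]1C[C@@H](O[Si](C)(C)C(C)(C)C)[C@@H]3C | intermediate (key-step product)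
19 | potassium C6=C7 enolate of 18 | [K+].[O-]C1=C[C@@]2(CC)CC(OCC)OC[C@@]2(CC)[C@H]3[C@H]1C[C@@H](O[Si](C)(C)C(C)(C)C)[C@@H]3C | intermediate (not isolated)
20 | C6=C7 enol trifluoromethanesulfonate of 18 | O=S(=O)(OC1=C[C@@]2(CC)CC(OCC)OC[C@@]2(CC)[C@H]3[C@H]1C[C@@H](O[Si](C)(C)C(C)(C)C)[C@@H]3C)C(F)(F)F | intermediate
21 | 7-ethyl C6=C7 alkene with cyclic ethyl acetal | CCC1=C[C@@]2(CC)CC(OCC)OC[C@@]2(CC)[C@H]3[C@H]1C[C@@H](O[Si](C)(C)C(C)(C)C)[C@@H]3C | intermediate
22 | lactol corresponding to 21 | CCC1=C[C@@]2(CC)CC(O)OC[C@@]2(CC)[C@H]3[C@H]1C[C@@H](O[Si](C)(C)C(C)(C)C)[C@@H]3C | intermediate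
23 | diol: 4α-(hydroxymethyl), 5α-(2-hydroxy-2-phenylethyl) | CCC1=C[C@](CC(O)c2ccccc2)(CC)[C@@](CC)(CO)[C@H]3[C@H]1C[C@@H](O[Si](C)(C)C(C)(C)C)[C@@H]3C | intermediate
24 | primary tert-butyldiphenylsilyl ether of 23 | CCC1=C[C@](CC(O)c2ccccc2)(CC)[C@@](CC)(CO[Si](c2ccccc2)(c2ccccc2)C(C)(C)C)[C@H]3[C@H]1C[C@@H](O[Si](C)(C)C(C)(C)C)[C@@H]3C | intermediate
25 | 5α-[(E)-2-phenylethenyl] bis(silyl ether) | CCC1=C[C@](/C=C/c2ccccc2)(CC)[C@@](CC)(CO[Si](c2ccccc2)(c2ccccc2)C(C)(C)C)[C@H]3[C@H]1C[C@@H](O[Si](C)(C)C(C)(C)C)[C@@H]3C | intermediate
26 | 2β-alcohol | CCC1=C[C@](/C=C/c2ccccc2)(CC)[C@@](CC)(CO[Si](c2ccccc2)(c2ccccc2)C(C)(C)C)[C@H]3[C@H]1C[C@@H](O)[C@@H]3C | intermediate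
27 | C2 ketone | CCC1=C[C@](/C=C/c2ccccc2)(CC)[C@@](CC)(CO[Si](c2ccccc2)(c2ccccc2)C(C)(C)C)[C@H]3[C@H]1CC(=O)[C@@H]3C | intermediate
28 | lithium C1=C2 enolate of 27 | [Li+].CCC1=C[C@](/C=C/c2ccccc2)(CC)[C@@](CC)(CO[Si](c2ccccc2)(c2ccccc2)C(C)(C)C)[C@H]3[C@H]1C=C([O-])[C@@H]3C | intermediate (not isolated)
29 | 1β-ethyl ketone | CCC1=C[C@](/C=C/c2ccccc2)(CC)[C@@](CC)(CO[Si](c2ccccc2)(c2ccccc2)C(C)(C)C)[C@H]3[C@H]1[C@@H](CC)C(=O)[C@@H]3C | intermediate
30 | 4α-(hydroxymethyl) ketone | CCC1=C[C@](/C=C/c2ccccc2)(CC)[C@@](CC)(CO)[C@H]3[C@H]1[C@@H](CC)C(=O)[C@@H]3C | intermediate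
31 | 4α-carbaldehyde | CCC1=C[C@](/C=C/c2ccccc2)(CC)[C@@](CC)(C=O)[C@H]3[C@H]1[C@@H](CC)C(=O)[C@@H]3C | intermediate
32 | isospiculoic acid A | CCC1=C[C@](/C=C/c2ccccc2)(CC)[C@@](CC)(C(=O)O)[C@H]2[C@H]1[C@@H](CC)C(=O)[C@@H]2C | target

## Step count and least certain steps

Total step count: 20. Longest linear sequence: 20 steps from 1; compounds 4, 7 and 16 are used as purchased.

**Step 8 (key step).** The open primary radical may take hydrogen from the stannane, or the closure may be too slow, because the β carbon is fully substituted and flanked by a quaternary carbon and 6-exo closures are inherently slower than 5-exo ones. Fallback, from 15 to 22, replacing the radical by a two-electron tethered conjugate addition: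
- 15 is acylated with methyl malonyl chloride and pyridine to the mixed malonate ester F1.
- Cs2CO3 in MeCN effects intramolecular Michael addition to C5 from the α face, driven by the stabilised enolate of the product, giving the cis-fused lactone ester F2.
- Krapcho dealkoxycarbonylation (LiCl, wet DMSO, 140 °C) gives the keto lactone F3.
- KN(SiMe3)2 and N-phenylbis(trifluoromethanesulfonimide) give the enol triflate lactone F4, and Et2Zn with Pd(dppf)Cl2 gives the 7-ethyl alkene lactone F5.
- i-Bu2AlH in CH2Cl2 at −78 °C reduces the lactone to lactol 22.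

**Step 4.** Ethylation may occur on the wrong face of C4, because the dianion ring is nearly flat and the bias comes only from the C3a hydrogen and the C3 methyl group; proton transfer could also lead to reaction at C6. Fallback, from 6 to 15, moving the stereo-determining event to a reversible Michael addition funnelled through an aldol closure:
- Methyl 2-ethyl-3-oxopentanoate F6 is made by C-ethylation of methyl 3-oxopentanoate (K2CO3, EtI).
- Robinson annulation of 6 with F6 (NaOMe, MeOH, reflux) gives the enone ester F7.
- LiAlH4 gives the allylic diol F8, and MnO2 reoxidises only the allylic alcohol to 15.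

**Step 6.** Ethyllithium may attack the ester, or add in conjugate fashion at C7 with loss of methoxide, because the C5 carbonyl is shielded by the quaternary C4. Fallback, from 12 to 15:
- LiAlH4 followed by aqueous HCl gives the transposed enone alcohol lacking the C5 ethyl group, F9.
- Et2CuLi with Me3SiCl adds ethyl to the now unsubstituted β carbon, giving the bis(trimethylsilyl) compound F10 (silyl enol ether and silyl ether).
- Saegusa–Ito oxidation with Pd(OAc)2 in MeCN and a mild acidic work-up restore the enone and the free alcohol, giving 15.

**Step 9.** Enolisation may occur toward C7a instead of C6, because the C6 methylene is neopentyl and both axial α hydrogens are shielded by the axial C4 ethyl group. Fallback, from 18 to 21, by a Shapiro sequence, in which dianion formation is directed to the less substituted α carbon: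
- 18 is condensed with 2,4,6-triisopropylbenzenesulfonyl hydrazide to the hydrazone F11.
- n-BuLi (2.2 equiv) and then I2 give the C7 vinyl iodide F12.
- Et2Zn with Pd(dppf)Cl2 gives 21.

**Step 13.** Silylation may be unselective, because the primary hydroxyl group is attached to a quaternary carbon next to another one and may react no faster than the benzylic secondary one; without clean protection, dehydration would be diverted into cyclic ether formation. Fallback, from 22 to 25, which never forms the diol:
- 22 is condensed with 4-methylbenzenesulfonyl hydrazide to the open-chain tosylhydrazone F13.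
- Barluenga coupling with bromobenzene (Pd2(dba)3, XPhos, LiOtBu, dioxane, 100 °C) gives the E-styrene alcohol F14 directly, by carbene migratory insertion and β-hydride elimination.
- Silylation of the only hydroxyl group with tert-butyl(chloro)diphenylsilane gives 25.

**Step 17.** Proton exchange between product and enolate may cause over-alkylation or loss of regiocontrol, because cyclopentanone enolates react slowly with iodoethane. Fallback, from 27 to 29:
- Kinetic aldol addition of the lithium enolate to acetaldehyde gives the β-hydroxy ketone F15.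
- Mesylation and elimination (MsCl, Et3N, then DBU) give the ethylidene ketone F16.
- Conjugate reduction with [(Ph3P)CuH]6, which leaves the styrene and ring alkene untouched, followed by base equilibration, gives 29.

## Further compounds

F1 | step 8 | methyl malonate ester of 15 (4α-CH2O–CO–CH2–CO2Me) | O=C1C=C(CC)[C@@](CC)(COC(=O)CC(=O)OC)[C@H]2[C@H]1C[C@@H](O[Si](C)(C)C(C)(C)C)[C@@H]2C
F2 | step 8 | cis-fused δ-lactone ester from intramolecular Michael addition (C5 quaternary, C7 ketone) | O=C1C[C@@]2(CC)C(C(=O)OC)C(=O)OC[C@@]2(CC)[C@H]3[C@H]1C[C@@H](O[Si](C)(C)C(C)(C)C)[C@@H]3C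
F3 | step 8 | keto δ-lactone after dealkoxycarbonylation | O=C1C[C@@]2(CC)CC(=O)OC[C@@]2(CC)[C@H]3[C@H]1C[C@@H](O[Si](C)(C)C(C)(C)C)[C@@H]3C
F4 | step 8 | C6=C7 enol trifluoromethanesulfonate of F3 | O=S(=O)(OC1=C[C@@]2(CC)CC(=O)OC[C@@]2(CC)[C@H]3[C@H]1C[C@@H](O[Si](C)(C)C(C)(C)C)[C@@H]3C)C(F)(F)F
F5 | step 8 | 7-ethyl C6=C7 alkene δ-lactone | CCC1=C[C@@]2(CC)CC(=O)OC[C@@]2(CC)[C@H]3[C@H]1C[C@@H](O[Si](C)(C)C(C)(C)C)[C@@H]3C
F6 | step 4 | methyl 2-ethyl-3-oxopentanoate | CCC(=O)C(CC)C(=O)OC
F7 | step 4 | methyl 2β-(tert-butyldimethylsilyloxy)-4β,5-diethyl-3α-methyl-7-oxo-2,3,3aα,4,7,7aβ-hexahydro-1H-indene-4α-carboxylate | O=C1C=C(CC)[C@@](CC)(C(=O)OC)[C@H]2[C@H]1C[C@@H](O[Si](C)(C)C(C)(C)C)[C@@H]2C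
F8 | step 4 | allylic diol from F7 (C7 carbinol, 4α-hydroxymethyl) | OC1C=C(CC)[C@@](CC)(CO)[C@H]2[C@H]1C[C@@H](O[Si](C)(C)C(C)(C)C)[C@@H]2C
F9 | step 6 | 2β-(tert-butyldimethylsilyloxy)-4β-ethyl-4α-(hydroxymethyl)-3α-methyl-1,2,3,3aα,4,7aβ-hexahydro-7H-inden-7-one | O=C1C=C[C@@](CC)(CO)[C@H]2[C@H]1C[C@@H](O[Si](C)(C)C(C)(C)C)[C@@H]2C
F10 | step 6 | C6=C7 trimethylsilyl enol ether with 5-ethyl and 4α-(trimethylsilyloxymethyl) | C[Si](C)(C)OC1=CC(CC)[C@@](CC)(CO[Si](C)(C)C)[C@H]2[C@H]1C[C@@H](O[Si](C)(C)C(C)(C)C)[C@@H]2C
F11 | step 9 | 2,4,6-triisopropylbenzenesulfonyl hydrazone of 18 | CC(C)c1cc(C(C)C)c(S(=O)(=O)NN=C2C[C@@]3(CC)CC(OCC)OC[C@@]3(CC)[C@H]4[C@H]2C[C@@H](O[Si](C)(C)C(C)(C)C)[C@@H]4C)c(C(C)C)c1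
F12 | step 9 | C7 vinyl iodide (C6=C7) with cyclic ethyl acetal | IC1=C[C@@]2(CC)CC(OCC)OC[C@@]2(CC)[C@H]3[C@H]1C[C@@H](O[Si](C)(C)C(C)(C)C)[C@@H]3C
F13 | step 13 | open-chain 4-methylbenzenesulfonyl hydrazone of the aldehyde form of 22 | CCC1=C[C@](CC=NNS(=O)(=O)c2ccc(C)cc2)(CC)[C@@](CC)(CO)[C@H]3[C@H]1C[C@@H](O[Si](C)(C)C(C)(C)C)[C@@H]3C
F14 | step 13 | 5α-[(E)-2-phenylethenyl] 4α-(hydroxymethyl) compound | CCC1=C[C@](/C=C/c2ccccc2)(CC)[C@@](CC)(CO)[C@H]3[C@H]1C[C@@H](O[Si](C)(C)C(C)(C)C)[C@@H]3C
F15 | step 17 | C1 (1-hydroxyethyl) aldol adduct of 27 | CCC1=C[C@](/C=C/c2ccccc2)(CC)[C@@](CC)(CO[Si](c2ccccc2)(c2ccccc2)C(C)(C)C)[C@H]3[C@H]1C(C(C)O)C(=O)[C@@H]3C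
F16 | step 17 | C1 ethylidene ketone | CCC1=C[C@](/C=C/c2ccccc2)(CC)[C@@](CC)(CO[Si](c2ccccc2)(c2ccccc2)C(C)(C)C)[C@H]3[C@H]1C(=CC)C(=O)[C@@H]3C
A1 | alternative 1 | methyl 5-cyano-1,4,5,7-tetraethyl-3-methyl-2-oxo-1,4,5,7a-tetrahydro-2H-indene-4-carboxylate | CCC1=C[C@](C#N)(CC)[C@@](CC)(C(=O)OC)C2=C(C)C(=O)[C@H](CC)[C@@H]12
A2 | alternative 1 | methyl (4Z,6E)-3-cyano-2,3,5-triethyl-2-(prop-1-yn-1-yl)nona-4,6-dienoate | CC/C=C/C(CC)=C\[C@](C#N)(CC)[C@@](CC)(C(=O)OC)C#CC
A3 | alternative 2 | 1,2,4-triethyl-2-[(E)-2-phenylethenyl]-5-[(E)-prop-1-enyl]-6-[1-(tert-butyldimethylsilyloxy)propan-2-yl]cyclohex-3-ene-1-carboxylic acid | CCC1=C[C@](/C=C/c2ccccc2)(CC)[C@@](CC)(C(=O)O)[C@H]([C@@H](C)CO[Si](C)(C)C(C)(C)C)[C@H]1/C=C/C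
A4 | alternative 2 | 3,6-diethyl-6-[(1E,3E)-2-ethyl-4-phenylbuta-1,3-dienyl]-5-[(E)-prop-1-enyl]-4-[1-(tert-butyldimethylsilyloxy)propan-2-yl]-2-(trimethylsilyloxy)-5,6-dihydro-4H-pyran | C[Si](C)(C)OC1=C(CC)[C@H]([C@@H](C)CO[Si](C)(C)C(C)(C)C)[C@@H](/C=C/C)[C@](CC)(/C=C(CC)/C=C/c2ccccc2)O1
A5 | alternative 3 | 4-tert-butyl 3-methyl 5-(tert-butyldimethylsilyloxymethyl)-1,4,5-triethyl-7,7-(ethylenedioxy)-2-oxo-trans-octahydroindene-3,4-dicarboxylate | CC[C@H]1C(=O)[C@H](C(=O)OC)[C@@H]2[C@@H]1C3(OCCO3)C[C@@](CC)(CO[Si](C)(C)C(C)(C)C)[C@@]2(CC)C(=O)OC(C)(C)C
A6 | alternative 3 | methyl 2-diazo-3-oxo-4-(ring A cyclohexyl)hexanoate: diazo keto ester side chain on C7a of the 7,7-(ethylenedioxy)cyclohexane carrying the C4 tert-butyl ester and C5 silyloxymethyl groups | CC[C@@H](C(=O)C(=[N+]=[N-])C(=O)OC)[C@@H]1C[C@](CC)(C(=O)OC(C)(C)C)[C@](CC)(CO[Si](C)(C)C(C)(C)C)CC12OCCO2
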